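**Plan**
- Ring numbering O1, C2 (carbonyl), C3, C4, C5: the carboxyl sits on C4, β to C2, and the methylene on C3, α to C2. The C4–CO2H and C3=CH2 bonds are therefore cut together, back to a C3=C4 butenolide, a carboxyl anion equivalent and an aminomethyl cation equivalent.
- The butenolide is cut at the lactone C2–O1 bond and at C4–C5 (aldehyde plus methyl propiolate); the aldehyde chain comes from pentadecanolide by C-methylation at its carbonyl carbon.
- Forward: side chain first (steps 1–4), then the C5 carbinol and the only ring (steps 5–6), then both ring substituents in one flask (step 7), then methylene formation and unmasking of ketone and acid (steps 8–10).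
- Stereochemistry: C5 (R) by catalyst control in the alkynylation; C4 (S) by substrate control, the nucleophile entering anti to the C5 chain; the C3 centre made in step 7 is transient.

Key step: step 7

Remark: lactone numbering as above is used throughout (the target is the 4S,5R trans acid, 2R,3S in acid nomenclature). (S)-BINOL is assumed to deliver the alkynyl group to the Si face of an unbranched aliphatic aldehyde, as it does with aryl aldehydes.

Step 1
Reactants: 1 pentadecanolide (oxacyclohexadecan-2-one)
Product: 2 15-hydroxy-N-methoxy-N-methylpentadecanamide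
Conditions: MeNH(OMe)·HCl, AlMe3, CH2Cl2, 0 °C to rt
Reagents that add atoms: N,O-dimethylhydroxylamine hydrochloride, `CNOC.Cl`
Why: Weinreb aminolysis, in which the aluminium amide formed from AlMe3 and the amine hydrochloride attacks the lactone carbonyl and opens the ring by acyl–oxygen cleavage, the standard way from a lactone to a hydroxy Weinreb amide.

Step 2
Reactants: 2 15-hydroxy-N-methoxy-N-methylpentadecanamide
Product: 3 16-hydroxyhexadecan-2-one
Conditions: MeMgBr (3 equiv), THF, 0 °C
Reagents that add atoms: methylmagnesium bromide, `C[Mg]Br`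
Why: Weinreb ketone synthesis, in which one equivalent of MeMgBr deprotonates the hydroxyl and the next adds to the amide to give a magnesium-chelated tetrahedral intermediate that survives until work-up, so addition should stop at the methyl ketone.

Step 3
Reactants: 3 16-hydroxyhexadecan-2-one
Product: 4 14-(2-methyl-1,3-dioxolan-2-yl)tetradecan-1-ol
Conditions: HOCH2CH2OH (excess), TsOH·H2O (cat.), toluene, reflux, Dean–Stark
Reagents that add atoms: ethane-1,2-diol, `OCCO`
Why: Acid-catalysed ketalisation driven by azeotropic removal of water, the excess diol outcompeting the remote primary hydroxyl so that only the dioxolane should form.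

Step 4
Reactants: 4 14-(2-methyl-1,3-dioxolan-2-yl)tetradecan-1-ol
Product: 5 14-(2-methyl-1,3-dioxolan-2-yl)tetradecanal
Conditions: TEMPO (cat.), PhI(OAc)2, CH2Cl2, rt
Reagents that add atoms: none
Why: Oxoammonium (TEMPO/PhI(OAc)2) oxidation of a primary alcohol, which stops at the aldehyde in the absence of water and is mild enough (anhydrous, only acetic acid formed) to leave the dioxolane intact.

Step 5
Reactants: 5 14-(2-methyl-1,3-dioxolan-2-yl)tetradecanal; 6 methyl propiolate
Product: 7 methyl (4R)-4-hydroxy-17-(2-methyl-1,3-dioxolan-2-yl)heptadec-2-ynoate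
Conditions: 6, Et2Zn, HMPA, CH2Cl2, rt; (S)-BINOL (cat.), Ti(OiPr)4 (1 equiv); then 5, rt
Reagents that add atoms: none
Why: BINOL–titanium-catalysed asymmetric alkynylzinc addition to an aldehyde, in which the zinc acetylide of 6 is delivered within the (S)-BINOL–titanium complex to the Si face of the aldehyde, setting the carbinol (the future lactone C5) as R by catalyst control.

Step 6
Reactants: 7 methyl (4R)-4-hydroxy-17-(2-methyl-1,3-dioxolan-2-yl)heptadec-2-ynoate
Product: 9 (5R)-5-[13-(2-methyl-1,3-dioxolan-2-yl)tridecyl]furan-2(5H)-one, via (Z)-hydroxy enoate 8 (not isolated)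
Conditions: H2 (1 atm), Pd/CaCO3 poisoned with Pb(OAc)2, quinoline, EtOAc, rt; then PPTS (cat.), CH2Cl2, rt
Reagents that add atoms: none
Why: Lindlar syn-semihydrogenation gives the Z-enoate, whose cis hydroxyl and ester groups close the butenolide by 5-exo-trig transesterification with loss of methanol, the carbinol stereocentre not being involved.

Step 7
Reactants: 9 (5R)-5-[13-(2-methyl-1,3-dioxolan-2-yl)tridecyl]furan-2(5H)-one; 10 tris(methylsulfanyl)methane; 11 dimethyl(methylidene)ammonium iodide
Product: 14 (3R,4S,5R)-3-[(dimethylamino)methyl]-5-[13-(2-methyl-1,3-dioxolan-2-yl)tridecyl]-4-[tris(methylsulfanyl)methyl]oxolan-2-one, via tris(methylsulfanyl)methyllithium 12 (not isolated), via lithium lactone enolate 13 (not isolated)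
Conditions: 10, n-BuLi, THF, −78 °C; then 9, −78 °C; then 11 (solid), −78 °C to 0 °C
Reagents that add atoms: none
Why: n-BuLi deprotonates 10 to the soft, bulky anion 12, which adds in a Michael sense to C4 of 9, and the resulting lithium enolate 13 (O–C2=C3) attacks the iminium carbon of 11 in a Mannich reaction, so the C4–C(SMe)3 and C3–CH2N bonds form in one flask. The closest known reaction type is the tandem conjugate addition of sulfur-stabilised carbanions (trithioorthoformate or dithiane anions) to butenolides with in-flask enolate trapping, joined to the aminomethylation of lactone enolates by this iminium salt. No ring is closed; the existing lactone only relays configuration. C4 is controlled by the C5 chain, the anion approaching the nearly planar butenolide on the face anti to the alkyl group to give the 4,5-trans (4S) adduct, and C3 is controlled by the new C4 group, the iminium ion entering anti to the C(SMe)3 group (3R), a centre erased in step 8. The step needs 1,4-addition rather than 1,2-addition or deprotonation at C5, which the delocalised sulfur-stabilised anion at −78 °C should secure, and it needs the enolate rather than leftover 12 to consume 11, which is secured by using 12 in only slight excess and adding 11 before warming so that retro-Michael loss of the trithiomethyl group cannot compete.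

Step 8
Reactants: 14 (3R,4S,5R)-3-[(dimethylamino)methyl]-5-[13-(2-methyl-1,3-dioxolan-2-yl)tridecyl]-4-[tris(methylsulfanyl)methyl]oxolan-2-one
Product: 16 (4S,5R)-3-methylidene-5-[13-(2-methyl-1,3-dioxolan-2-yl)tridecyl]-4-[tris(methylsulfanyl)methyl]oxolan-2-one, via trimethylammonium iodide 15 (not isolated)
Conditions: MeI, MeOH, rt; evaporate; then aq NaHCO3, EtOAc, rt
Reagents that add atoms: none
Why: Exhaustive N-methylation followed by E1cB (Hofmann-type) loss of trimethylamine from the β-ammonio lactone is the standard way from a Mannich base to an α-methylene lactone, and bicarbonate is too weak a base to move the alkene into the ring or to disturb C4 and C5.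

Step 9
Reactants: 16 (4S,5R)-3-methylidene-5-[13-(2-methyl-1,3-dioxolan-2-yl)tridecyl]-4-[tris(methylsulfanyl)methyl]oxolan-2-one
Product: 17 (4S,5R)-3-methylidene-5-(14-oxopentadecyl)-4-[tris(methylsulfanyl)methyl]oxolan-2-one
Conditions: 1 M aq HCl, THF, rt
Reagents that add atoms: water, `O`
Why: Acid-catalysed ketal hydrolysis through the oxocarbenium ion, under which a trithioorthoester (which needs a thiophile or much stronger acid), the lactone and the conjugated methylene should all be stable.

Step 10
Reactants: 17 (4S,5R)-3-methylidene-5-(14-oxopentadecyl)-4-[tris(methylsulfanyl)methyl]oxolan-2-one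
Product: 19 (2R,3S)-4-methylidene-5-oxo-2-(14-oxopentadecyl)oxolane-3-carboxylic acid, via S-methyl thioester 18 (not isolated)
Conditions: Hg(O2CCF3)2 (4 equiv), MeCN–H2O (4:1), 0 °C to rt
Reagents that add atoms: water, `O`
Why: Mercury-assisted hydrolysis of a trithioorthoester, in which thiophilic divalent mercury removes methanethiolate, water captures the bis(methylsulfanyl)carbenium ion to give thioester 18 and a second mercury-activated acyl substitution by water gives the acid, while the thiol stays bound to mercury and the non-basic medium should leave C4 and the exocyclic alkene untouched.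

**Compound list**
1 | pentadecanolide (oxacyclohexadecan-2-one) | `O=C1CCCCCCCCCCCCCCO1` | starting material
2 | 15-hydroxy-N-methoxy-N-methylpentadecanamide | `CON(C)C(=O)CCCCCCCCCCCCCCO` | intermediate
3 | 16-hydroxyhexadecan-2-one | `CC(=O)CCCCCCCCCCCCCCO` | intermediate
4 | 14-(2-methyl-1,3-dioxolan-2-yl)tetradecan-1-ol | `CC1(OCCO1)CCCCCCCCCCCCCCO` | intermediate
5 | 14-(2-methyl-1,3-dioxolan-2-yl)tetradecanal | `CC1(OCCO1)CCCCCCCCCCCCCC=O` | intermediate
6 | methyl propiolate | `C#CC(=O)OC` | starting material
7 | methyl (4R)-4-hydroxy-17-(2-methyl-1,3-dioxolan-2-yl)heptadec-2-ynoate | `COC(=O)C#C[C@H](O)CCCCCCCCCCCCCC1(C)OCCO1` | intermediate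
8 | methyl (2Z,4R)-4-hydroxy-17-(2-methyl-1,3-dioxolan-2-yl)heptadec-2-enoate (not isolated) | `COC(=O)/C=C\[C@H](O)CCCCCCCCCCCCCC1(C)OCCO1` | intermediate
9 | (5R)-5-[13-(2-methyl-1,3-dioxolan-2-yl)tridecyl]furan-2(5H)-one | `O=C1C=C[C@@H](CCCCCCCCCCCCCC2(C)OCCO2)O1` | intermediate
10 | tris(methylsulfanyl)methane | `CSC(SC)SC` | starting material
11 | dimethyl(methylidene)ammonium iodide | `C=[N+](C)C.[I-]` | starting material
12 | tris(methylsulfanyl)methyllithium (not isolated) | `[Li]C(SC)(SC)SC` | intermediate
13 | lithium (4S,5R)-5-[13-(2-methyl-1,3-dioxolan-2-yl)tridecyl]-4-[tris(methylsulfanyl)methyl]-4,5-dihydrofuran-2-olate (not isolated) | `[Li]OC1=C[C@H](C(SC)(SC)SC)[C@@H](CCCCCCCCCCCCCC2(C)OCCO2)O1` | intermediate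
14 | (3R,4S,5R)-3-[(dimethylamino)methyl]-5-[13-(2-methyl-1,3-dioxolan-2-yl)tridecyl]-4-[tris(methylsulfanyl)methyl]oxolan-2-one | `CN(C)C[C@@H]1C(=O)O[C@H](CCCCCCCCCCCCCC2(C)OCCO2)[C@H]1C(SC)(SC)SC` | intermediate
15 | N,N,N-trimethyl-1-{(3R,4S,5R)-5-[13-(2-methyl-1,3-dioxolan-2-yl)tridecyl]-2-oxo-4-[tris(methylsulfanyl)methyl]oxolan-3-yl}methanaminium iodide (not isolated) | `C[N+](C)(C)C[C@@H]1C(=O)O[C@H](CCCCCCCCCCCCCC2(C)OCCO2)[C@H]1C(SC)(SC)SC.[I-]` | intermediate
16 | (4S,5R)-3-methylidene-5-[13-(2-methyl-1,3-dioxolan-2-yl)tridecyl]-4-[tris(methylsulfanyl)methyl]oxolan-2-one | `C=C1C(=O)O[C@H](CCCCCCCCCCCCCC2(C)OCCO2)[C@H]1C(SC)(SC)SC` | intermediate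
17 | (4S,5R)-3-methylidene-5-(14-oxopentadecyl)-4-[tris(methylsulfanyl)methyl]oxolan-2-one | `C=C1C(=O)O[C@H](CCCCCCCCCCCCCC(C)=O)[C@H]1C(SC)(SC)SC` | intermediate
18 | S-methyl (2R,3S)-4-methylidene-5-oxo-2-(14-oxopentadecyl)oxolane-3-carbothioate (not isolated) | `C=C1C(=O)O[C@H](CCCCCCCCCCCCCC(C)=O)[C@H]1C(=O)SC` | intermediate
19 | (2R,3S)-4-methylidene-5-oxo-2-(14-oxopentadecyl)oxolane-3-carboxylic acid | `C=C1C(=O)O[C@H](CCCCCCCCCCCCCC(C)=O)[C@H]1C(=O)O` | target

**Step count and risks**
Total steps: 10. Longest linear sequence: 10 steps (1 to 19).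

Step 7 is the most exposed. The enolate may be quenched by proton transfer, or may revert by loss of the trithiomethyl anion on warming, before the sparingly soluble iminium salt has reacted; surplus anion may also consume the iminium salt. The fallback separates the two bond formations. Setting out from 9, the conjugate addition of 12 is run alone and quenched at −78 °C with acetic acid to give the saturated (4S,5R)-4-[tris(methylsulfanyl)methyl] lactone F1. F1 is then deprotonated with lithium diisopropylamide (THF, −78 °C) and the clean enolate is treated with dimethyl(methylidene)ammonium iodide. This comes back to the route at 14.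

Step 10 is next. At the carbenium stage a proton may be lost from C4 to give a ketene dithioacetal conjugated with the methylene, through which the alkene can migrate into the ring or C4 can epimerise. Mercury may also add to the alkene, or hydrolysis may stall at the thioester. The fallback hydrolyses the orthothioester before the methylene exists. Setting out from 14, Hg(O2CCF3)2 in aqueous MeCN followed by dilute HCl removes orthothioester and ketal to give the amino keto acid F2. MeI with NaHCO3 in MeOH then quaternises the amine to the trimethylammonium carboxylate F3, which loses trimethylamine in the same flask. Acidification gives 19, where the fallback rejoins the route.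

Step 5 is third. Facial selectivity may be insufficient with an unbranched aliphatic aldehyde, and ethyl transfer from Et2Zn or aldol self-condensation may compete. The fallback replaces catalyst-controlled addition by reagent-controlled reduction. Setting out from 5, lithium methyl propiolate (6, LiN(SiMe3)2, THF, −78 °C) adds to give the racemic hydroxy ynoate F4. Dess–Martin periodinane oxidises it to the ynone F5. Midland reduction with B-(3-pinanyl)-9-borabicyclo[3.3.1]nonane prepared from (+)-α-pinene, which gives R carbinols from alkynyl ketones, then returns to the route at 7.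

**Further compounds**
F1 | step 7 | (4S,5R)-5-[13-(2-methyl-1,3-dioxolan-2-yl)tridecyl]-4-[tris(methylsulfanyl)methyl]oxolan-2-one | `O=C1C[C@H](C(SC)(SC)SC)[C@@H](CCCCCCCCCCCCCC2(C)OCCO2)O1`
F2 | step 10 | (2R,3S,4R)-4-[(dimethylamino)methyl]-5-oxo-2-(14-oxopentadecyl)oxolane-3-carboxylic acid | `CN(C)C[C@@H]1C(=O)O[C@H](CCCCCCCCCCCCCC(C)=O)[C@H]1C(=O)O`
F3 | step 10 | (2R,3S,4R)-5-oxo-2-(14-oxopentadecyl)-4-[(trimethylammonio)methyl]oxolane-3-carboxylate (inner salt) | `C[N+](C)(C)C[C@@H]1C(=O)O[C@H](CCCCCCCCCCCCCC(C)=O)[C@H]1C(=O)[O-]`
F4 | step 5 | racemic methyl 4-hydroxy-17-(2-methyl-1,3-dioxolan-2-yl)heptadec-2-ynoate | `COC(=O)C#CC(O)CCCCCCCCCCCCCC1(C)OCCO1`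
F5 | step 5 | methyl 17-(2-methyl-1,3-dioxolan-2-yl)-4-oxoheptadec-2-ynoate | `COC(=O)C#CC(=O)CCCCCCCCCCCCCC1(C)OCCO1`
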